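The geranyl chain on C6 is cut in this order: C6''=C7'' (Wittig), C4''–C5'' (aliphatic Claisen shift, O–C2'' being the bond given up), C2''–C3'' (isopropenyl addition to an arylacetaldehyde), C6–C1'' (aromatic Claisen shift from O5); the 7- and 3'-O-methyl groups lead back to (2S)-hesperetin.
Enabling feature: on the C6 side chain of ring A the E-trisubstituted C2''=C3'' alkene and C6''=C7'' are separated by C4'' and C5'' (a 1,5-diene), so C3''–C6'' maps onto the γ,δ-unsaturated aldehyde that the 3,3-shift of an allyl vinyl ether delivers.
Forward: rings A, B and C come ready-made with hesperetin and no ring is closed; the chain is joined as allyl on O5, moved to C6, cut back to a C2 aldehyde, then grown by isopropenyl (C3), vinyl (C2, Claisen) and isopropylidene (C3).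
Stereochemistry: C2 (S) is bought with hesperetin and kept by avoiding strong base at C3; the E geometry at C2''=C3'' comes from the chair transition state of the Claisen step; the C2'' carbinol is made as both epimers and erased.

Key step: step 7

Assumption: (2S)-hesperetin of high enantiomeric purity is commercially available; lacking a free 4'-OH, its C2 centre should not epimerise under the weak amine bases used.
Numbering: flavanone (2-arylchroman-4-one) locants; ring C holds O1, C2, C3, C4; ring A holds C4a to C8a; ring B is the 2-aryl group (primed); side-chain carbons on C6 are double-primed, counted from the ring.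

**Step 1**
Reactants: 1 (2S)-hesperetin
Product: 2 (2S)-5-hydroxy-7,3',4'-trimethoxyflavanone
Conditions: TMSCHN2 (2 M in hexanes, 2.5 equiv), i-Pr2NEt (2.5 equiv), MeCN/MeOH 9:1, 0 °C to rt
Reagents that add atoms: trimethylsilyldiazomethane, C[Si](C)(C)C=[N+]=[N-]
Why: Diazoalkane O-methylation of phenols: the acidic 7-OH and the free 3'-OH are methylated, whereas the 5-OH, hydrogen-bonded to the C4 carbonyl, should stay free; the weak amine base does not open ring C and no stereocenter is touched.

**Step 2**
Reactants: 2 (2S)-5-hydroxy-7,3',4'-trimethoxyflavanone; 3 allyl alcohol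
Product: 4 (2S)-5-allyloxy-7,3',4'-trimethoxyflavanone
Conditions: PPh3 (2 equiv), DIAD (2 equiv), 3 (2.5 equiv), THF, 0 °C to rt
Reagents that add atoms: none
Why: Mitsunobu etherification: the chelated 5-OH is acidic enough to be alkylated by the allyloxyphosphonium ion under near-neutral conditions, which avoids the chalcone opening that carbonate bases and allyl halides can cause on flavanones.

**Step 3**
Reactants: 4 (2S)-5-allyloxy-7,3',4'-trimethoxyflavanone
Product: 5 (2S)-6-allyl-5-hydroxy-7,3',4'-trimethoxyflavanone
Conditions: Eu(fod)3 (fod = 6,6,7,7,8,8,8-heptafluoro-2,2-dimethyloctane-3,5-dionate; 10 mol %), toluene, 100 °C, sealed tube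
Reagents that add atoms: none
Why: Aromatic Claisen rearrangement accelerated by trivalent europium chelated between O5 and the C4 carbonyl: the 3,3-shift can only reach C6 because C4a is blocked, and for an unsubstituted allyl group the dienone should tautomerise to the phenol faster than a second shift to C8 can occur; no new stereocenter.

**Step 4**
Reactants: 5 (2S)-6-allyl-5-hydroxy-7,3',4'-trimethoxyflavanone
Product: 6 (2S)-6-allyl-7,3',4'-trimethoxy-5-(methoxymethoxy)flavanone
Conditions: MOMCl (4 equiv), i-Pr2NEt (5 equiv), Bu4NI (cat.), CH2Cl2, 0 to 40 °C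
Reagents that add atoms: chloromethyl methyl ether, COCCl
Why: MOM ether formation (O-alkylation of a phenol): iodide-activated MOMCl captures the phenoxide made by a hindered amine that is too weak to deprotonate C3, so ring C and C2 should be unaffected; the acetal shields O5 from the chromium reagent, the mercury salt and the ylide used later.

**Step 5**
Reactants: 6 (2S)-6-allyl-7,3',4'-trimethoxy-5-(methoxymethoxy)flavanone
Product: 8 (2S)-7,3',4'-trimethoxy-5-(methoxymethoxy)-6-(2-oxoethyl)flavanone, via side-chain 1,2-diol 7 (not isolated)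
Conditions: OsO4 (2 mol %), NaIO4 (4 equiv), 2,6-lutidine (2 equiv), dioxane/H2O 3:1, rt
Reagents that add atoms: osmium tetroxide, O=[Os](=O)(=O)=O (oxygen carrier); sodium periodate, [Na+].[O-]I(=O)(=O)=O, and water, O (they restore the oxygen on osmium)
Why: Lemieux–Johnson oxidation: catalytic OsO4 dihydroxylates the only alkene and periodate cleaves the diol in the same flask while 2,6-lutidine buffers the medium; the electron-rich rings, the acetal and C2 are not affected.

**Step 6**
Reactants: 8 (2S)-7,3',4'-trimethoxy-5-(methoxymethoxy)-6-(2-oxoethyl)flavanone; 9 2-bromopropene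
Product: 10 (2S)-6-[(2RS)-2-hydroxy-3-methylbut-3-enyl]-7,3',4'-trimethoxy-5-(methoxymethoxy)flavanone (both carbinol epimers)
Conditions: 9 (3 equiv), CrCl2 (5 equiv), NiCl2 (2 mol %), DMF, rt
Reagents that add atoms: none
Why: Nozaki–Hiyama–Kishi reaction: the nickel-catalysed alkenylchromium reagent adds to aldehydes but not to ketones and is not basic, so the C4 ketone, C3–H and the enolisable aldehyde are left alone; the C2'' carbinol centre forms without control and both epimers are carried on because step 7 destroys it.

**Step 7**
Reactants: 10 (2S)-6-[(2RS)-2-hydroxy-3-methylbut-3-enyl]-7,3',4'-trimethoxy-5-(methoxymethoxy)flavanone; 11 ethyl vinyl ether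
Product: 13 (2S)-6-[(2E)-3-methyl-6-oxohex-2-enyl]-7,3',4'-trimethoxy-5-(methoxymethoxy)flavanone, via allyl vinyl ether 12 (not isolated)
Conditions: Hg(OAc)2 (0.3 equiv), 11 (solvent), 35 °C; solvent exchanged to toluene over K2CO3 without purification; 120 °C, sealed tube
Reagents that add atoms: none
Why: Divalent mercury catalyses vinyl exchange between the C2'' hydroxyl and ethyl vinyl ether (alkoxymercuration, then loss of ethanol) to give allyl vinyl ether 12, which on heating undergoes a concerted 3,3-sigmatropic shift through a chair transition state that joins the vinyl terminus (C5'') to the methylene carbon C4'' while O–C2'' breaks. The closest known reaction type is the aliphatic Claisen rearrangement of vinyl ethers of secondary 2-methylallyl alcohols, a standard route to E-trisubstituted γ,δ-unsaturated aldehydes. No ring is closed, so no mode of closure applies, and no stereocenter is created; C2'' becomes sp2, so both epimers of 10 give the same product. The selectivity needed is E over Z at C2''=C3'': the arylmethyl group (C1'') on C2'' takes the pseudo-equatorial site of the chair to avoid 1,3-diaxial contact with the vinyl ether, which places C1'' trans to C4''; any minor Z isomer would be removed by chromatography. The medium is neutral, so ring C stays closed and C2 keeps its configuration, and the MOM ether keeps O5 from adding to the vinyl ether or to the mercury-activated alkene.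

**Step 8**
Reactants: 13 (2S)-6-[(2E)-3-methyl-6-oxohex-2-enyl]-7,3',4'-trimethoxy-5-(methoxymethoxy)flavanone; 14 isopropyltriphenylphosphonium iodide
Product: 15 (2S)-6-[(2E)-3,7-dimethylocta-2,6-dienyl]-7,3',4'-trimethoxy-5-(methoxymethoxy)flavanone
Conditions: 14 (1.15 equiv), KN(SiMe3)2 (1.1 equiv), THF, 0 °C; ylide solution added slowly to 13 in THF, −78 to 0 °C
Reagents that add atoms: none
Why: Wittig olefination: the non-stabilised isopropylidene ylide adds at −78 °C to the aliphatic aldehyde far faster than to the C4 ketone, which is deactivated by three ortho/para oxygen donors, and slow addition of ylide made with a slight deficit of base limits deprotonation at C3; the new alkene carries two identical methyl groups, so no geometry issue arises.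

**Step 9**
Reactants: 15 (2S)-6-[(2E)-3,7-dimethylocta-2,6-dienyl]-7,3',4'-trimethoxy-5-(methoxymethoxy)flavanone
Product: 16 (2S)-6-[(2E)-3,7-dimethylocta-2,6-dienyl]-5-hydroxy-7,3',4'-trimethoxyflavanone (CNP0310479.1)
Conditions: HCl (0.5 M in MeOH), 25 to 40 °C
Reagents that add atoms: none
Why: Acid-catalysed acetal methanolysis (MOM cleavage): the MOM ether peri to the C4 carbonyl should cleave under acid too mild to protonate the two trisubstituted alkenes, and the freed 5-OH, tied in a hydrogen bond to the carbonyl, should not add to the side chain; dilute acid does not epimerise C2.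

**Compound list**
1 | (2S)-hesperetin, (2S)-5,7,3'-trihydroxy-4'-methoxyflavanone | COc1ccc([C@@H]2CC(=O)c3c(O)cc(O)cc3O2)cc1O | starting material
2 | (2S)-5-hydroxy-7,3',4'-trimethoxyflavanone | COc1ccc([C@@H]2CC(=O)c3c(O)cc(OC)cc3O2)cc1OC | intermediate
3 | allyl alcohol | C=CCO | starting material
4 | (2S)-5-allyloxy-7,3',4'-trimethoxyflavanone | COc1ccc([C@@H]2CC(=O)c3c(OCC=C)cc(OC)cc3O2)cc1OC | intermediate
5 | (2S)-6-allyl-5-hydroxy-7,3',4'-trimethoxyflavanone | COc1ccc([C@@H]2CC(=O)c3c(cc(OC)c(CC=C)c3O)O2)cc1OC | intermediate
6 | (2S)-6-allyl-7,3',4'-trimethoxy-5-(methoxymethoxy)flavanone | COc1ccc([C@@H]2CC(=O)c3c(cc(OC)c(CC=C)c3OCOC)O2)cc1OC | intermediate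
7 | (2S)-6-(2,3-dihydroxypropyl)-7,3',4'-trimethoxy-5-(methoxymethoxy)flavanone, both diol epimers, not isolated | COc1ccc([C@@H]2CC(=O)c3c(cc(OC)c(CC(O)CO)c3OCOC)O2)cc1OC | intermediate
8 | (2S)-7,3',4'-trimethoxy-5-(methoxymethoxy)-6-(2-oxoethyl)flavanone | COc1ccc([C@@H]2CC(=O)c3c(cc(OC)c(CC=O)c3OCOC)O2)cc1OC | intermediate
9 | 2-bromopropene | CC(Br)=C | starting material
10 | (2S)-6-[(2RS)-2-hydroxy-3-methylbut-3-enyl]-7,3',4'-trimethoxy-5-(methoxymethoxy)flavanone, both carbinol epimers | COc1ccc([C@@H]2CC(=O)c3c(cc(OC)c(CC(O)C(C)=C)c3OCOC)O2)cc1OC | intermediate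
11 | ethyl vinyl ether | C=COCC | starting material
12 | (2S)-6-[2-(ethenyloxy)-3-methylbut-3-enyl]-7,3',4'-trimethoxy-5-(methoxymethoxy)flavanone, both ether epimers, not isolated | COc1ccc([C@@H]2CC(=O)c3c(cc(OC)c(CC(OC=C)C(C)=C)c3OCOC)O2)cc1OC | intermediate
13 | (2S)-6-[(2E)-3-methyl-6-oxohex-2-enyl]-7,3',4'-trimethoxy-5-(methoxymethoxy)flavanone | COc1ccc([C@@H]2CC(=O)c3c(cc(OC)c(C/C=C(\C)CCC=O)c3OCOC)O2)cc1OC | intermediate
14 | isopropyltriphenylphosphonium iodide | CC(C)[P+](c1ccccc1)(c1ccccc1)c1ccccc1.[I-] | starting material
15 | (2S)-6-[(2E)-3,7-dimethylocta-2,6-dienyl]-7,3',4'-trimethoxy-5-(methoxymethoxy)flavanone | COc1ccc([C@@H]2CC(=O)c3c(cc(OC)c(C/C=C(\C)CCC=C(C)C)c3OCOC)O2)cc1OC | intermediate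
16 | (2S)-6-[(2E)-3,7-dimethylocta-2,6-dienyl]-5-hydroxy-7,3',4'-trimethoxyflavanone | COc1ccc([C@@H]2CC(=O)c3c(cc(OC)c(C/C=C(\C)CCC=C(C)C)c3O)O2)cc1OC | target

Total step count: 9. Longest linear sequence: 9 steps (1 to 16).

**Steps most likely to fail**

Step 8. The basic ylide may deprotonate C3 and trigger β-elimination of the ring-C aryloxide (retro-oxa-Michael opening, which would erase C2), or it may enolise the aldehyde instead of adding to it. The fallback sets out from 13 and avoids any base: aldehyde-selective methylenation with CH2I2, Zn and Ti(OiPr)4 in THF should give (2S)-6-[(2E)-3-methylhepta-2,6-dienyl]-7,3',4'-trimethoxy-5-(methoxymethoxy)flavanone F1. Cross-metathesis of F1 with excess 2-methylbut-2-ene (second-generation Grubbs catalyst, CH2Cl2, 40 °C) then installs the isopropylidene terminus and comes back to the route at 15. The hindered trisubstituted C2''=C3'' alkene should not take part.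

Step 5. Over-oxidation at the doubly activated benzylic position, or self-condensation of the enolisable arylacetaldehyde during cleavage and handling, would starve step 6. The fallback sets out from 6 and never passes through the aldehyde: cross-metathesis with 2-methylbut-2-ene (second-generation Grubbs catalyst, CH2Cl2, 40 °C) gives (2S)-7,3',4'-trimethoxy-5-(methoxymethoxy)-6-(3-methylbut-2-enyl)flavanone F2. The Schenck ene reaction of F2 with singlet oxygen (O2, tetraphenylporphyrin, visible light, CH2Cl2, 0 °C) gives (2S)-6-(2-hydroperoxy-3-methylbut-3-enyl)-7,3',4'-trimethoxy-5-(methoxymethoxy)flavanone F3, and the regioisomeric tertiary hydroperoxide formed by benzylic hydrogen abstraction would be separated. Reduction of F3 with PPh3 comes back to the route at 10.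

Step 3. The 3,3-shift of an unsubstituted allyl ether may be too slow at a temperature that the C2 centre tolerates, or the dienone may leak into the para pathway (second shift to C8). The fallback sets out from 2 and replaces rearrangement by cross-coupling: iodination next to the chelated phenol with benzyltrimethylammonium dichloroiodate and CaCO3 in CH2Cl2/MeOH should give (2S)-5-hydroxy-6-iodo-7,3',4'-trimethoxyflavanone F4. Stille coupling of F4 with allyltributylstannane (Pd(PPh3)4, zerovalent palladium, DMF, 80 °C) comes back to the route at 5, so that steps 2 and 3 are bypassed.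

**Further compounds**
F1 | step 8 | (2S)-6-[(2E)-3-methylhepta-2,6-dienyl]-7,3',4'-trimethoxy-5-(methoxymethoxy)flavanone | COc1ccc([C@@H]2CC(=O)c3c(cc(OC)c(C/C=C(\C)CCC=C)c3OCOC)O2)cc1OC
F2 | step 5 | (2S)-7,3',4'-trimethoxy-5-(methoxymethoxy)-6-(3-methylbut-2-enyl)flavanone | COc1ccc([C@@H]2CC(=O)c3c(cc(OC)c(CC=C(C)C)c3OCOC)O2)cc1OC
F3 | step 5 | (2S)-6-(2-hydroperoxy-3-methylbut-3-enyl)-7,3',4'-trimethoxy-5-(methoxymethoxy)flavanone, both epimers | COc1ccc([C@@H]2CC(=O)c3c(cc(OC)c(CC(OO)C(C)=C)c3OCOC)O2)cc1OC
F4 | step 3 | (2S)-5-hydroxy-6-iodo-7,3',4'-trimethoxyflavanone | COc1ccc([C@@H]2CC(=O)c3c(cc(OC)c(I)c3O)O2)cc1OC
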